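**Assumption:** CIP analysis of the SMILES (O > isopropyl > allylic ring CH2 > other ring CH2) gives R at the carbinol carbon, so the target is the (R)-terpinen-4-yl ester. The sense of induction of the chiral acid in step 2 cannot be predicted, so its antipode is fixed by a screening run.

## Retrosynthetic overview

1. Target 8 ⇒ dibromide 6 + two prenyl boronates 7 (double aryl–allyl Suzuki–Miyaura coupling, last, so the acid-labile prenyl groups never see the cationic step).
2. 6 ⇒ neryl ester 3 by a catalytic asymmetric tail-to-head cycloisomerisation: C1–C6 closure to the α-terpinyl cation, 1,2-hydride shift to the terpinen-4-yl cation, return of the same carboxylate at C4. This one step forms the ring, the ester C–O bond and the only stereocentre, with no by-product.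
3. 3 ⇒ nerol 2 + 3,5-dibromo-4-methoxybenzoic acid 1 (Steglich esterification).
4. Ring order: only the cyclohexene ring is built (step 2); the arene is bought.

## Route

**Step 1**
Reactants: 1 3,5-dibromo-4-methoxybenzoic acid; 2 nerol [(2Z)-3,7-dimethylocta-2,6-dien-1-ol]
Product: 3 (2Z)-3,7-dimethylocta-2,6-dien-1-yl 3,5-dibromo-4-methoxybenzoate (neryl ester)
Conditions: DCC (1.1 equiv), DMAP (0.1 equiv), CH2Cl2, 0 °C → rt
Reagents that add atoms: none
Why: Steglich esterification, in which DCC activates 1 as the O-acylisourea and DMAP relays the acyl group to the unhindered primary allylic alcohol under neutral conditions that leave the Z-alkene and the aryl bromides untouched; no stereocentre is formed.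

**Step 2**
Reactants: 3 neryl 3,5-dibromo-4-methoxybenzoate
Product: 6 (1R)-4-methyl-1-(propan-2-yl)cyclohex-3-en-1-yl 3,5-dibromo-4-methoxybenzoate, via α-terpinyl cation ion pair 4 (not isolated), via terpinen-4-yl cation ion pair 5 (not isolated)
Conditions: confined chiral IDPi Brønsted acid (BINOL-derived imidodiphosphorimidate, N-triflyl core, 5 mol%, antipode by screening), 5 Å MS, CHCl3/methylcyclohexane 1:1, 0.05 M, −40 °C; Et3N quench at −40 °C
Reagents that add atoms: none
Why: Proposed new method: the confined chiral acid protonates the ester carbonyl, the 6,7-alkene displaces the carboxylic acid from C1 anti (tail-to-head closure) to give cation 4, the 1,2-hydride shift (tertiary to tertiary, low barrier) moves the charge to the ring carbon next to the spot where the acid, still hydrogen-bonded to the chiral anion, was left, and this acid then adds to one enantiotopic face of the planar cation 5 inside the catalyst pocket (the transient stereocentre of 4 is erased in 5, and the antipode giving R is picked by screening), while the low temperature keeps the non-allylic tertiary ester product, which ionises more slowly than the allylic ester 3, from re-ionising; the closest known reaction types are acid-capsule- and chiral hydrogen-bond-donor-catalysed tail-to-head cyclisations of neryl and geranyl esters or chlorides (which pass through the same hydride shift), internal return in linalyl/neryl ester solvolysis, and IDPi-catalysed asymmetric hydroalkoxylation and hydrolactonisation of unactivated alkenes, where a tertiary cationic centre is captured by oxygen enantioselectively.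

**Step 3**
Reactants: 6 (R)-terpinen-4-yl 3,5-dibromo-4-methoxybenzoate; 7 3-methylbut-2-en-1-ylboronic acid pinacol ester (prenyl-Bpin, 3.0 equiv)
Product: 8 (1R)-4-methyl-1-(propan-2-yl)cyclohex-3-en-1-yl 4-methoxy-3,5-bis(3-methylbut-2-en-1-yl)benzoate (target)
Conditions: t-BuXPhos Pd G3 (4 mol%), aq K3PO4 (4 equiv), THF, 40 °C
Reagents that add atoms: none
Why: Double aryl–allyl Suzuki–Miyaura coupling, in which the bulky di-tert-butylbiarylphosphine lets the allyl–Pd intermediate equilibrate (σ–π–σ) to the less hindered primary terminus before reductive elimination, giving the linear prenyl rather than the reverse-prenyl isomer, while the hindered tertiary benzoate, the ring alkene and the quaternary stereocentre are inert to Pd(0) and aqueous phosphate at 40 °C.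

## Compound list

1 | 3,5-dibromo-4-methoxybenzoic acid | COc1c(Br)cc(cc1Br)C(=O)O | starting material
2 | nerol, (2Z)-3,7-dimethylocta-2,6-dien-1-ol | OC/C=C(C)\CCC=C(C)C | starting material
3 | (2Z)-3,7-dimethylocta-2,6-dien-1-yl 3,5-dibromo-4-methoxybenzoate | COc1c(Br)cc(cc1Br)C(=O)OC/C=C(C)\CCC=C(C)C | intermediate
4 | α-terpinyl cation [2-(4-methylcyclohex-3-en-1-yl)propan-2-ylium] paired with 3,5-dibromo-4-methoxybenzoate (the latter held as the acid on the chiral catalyst anion); ring C–H stereocentre transient and erased in 5, so left unspecified | CC1=CCC(CC1)[C+](C)C.COc1c(Br)cc(cc1Br)C([O-])=O | intermediate (not isolated)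
5 | terpinen-4-yl cation [4-methyl-1-(propan-2-yl)cyclohex-3-en-1-ylium, achiral] paired with 3,5-dibromo-4-methoxybenzoate | CC1=CC[C+](CC1)C(C)C.COc1c(Br)cc(cc1Br)C([O-])=O | intermediate (not isolated)
6 | (1R)-4-methyl-1-(propan-2-yl)cyclohex-3-en-1-yl 3,5-dibromo-4-methoxybenzoate | COc1c(Br)cc(cc1Br)C(=O)O[C@@]1(C(C)C)CC=C(C)CC1 | intermediate
7 | 4,4,5,5-tetramethyl-2-(3-methylbut-2-en-1-yl)-1,3,2-dioxaborolane (prenyl-Bpin) | CC(C)=CCB1OC(C)(C)C(C)(C)O1 | starting material
8 | (1R)-4-methyl-1-(propan-2-yl)cyclohex-3-en-1-yl 4-methoxy-3,5-bis(3-methylbut-2-en-1-yl)benzoate | COc1c(CC=C(C)C)cc(C(=O)O[C@@]2(C(C)C)CC=C(C)CC2)cc1CC=C(C)C | target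

## Summary

Total step count: 3. Longest linear sequence: 3 steps (1 or 2 → 3 → 6 → 8).

## Steps most likely to fail

**Step 2 (highest risk).** Four things can go wrong:
- the carboxylate may return at the exocyclic carbon of 4 and give the α-terpinyl ester;
- cation 5 may lose a proton to terpinolene or α-/γ-terpinene plus acid 1;
- the two faces of 5 differ only in the position of the ring alkene, so the ee may be low;
- the product may re-ionise and erode.

Fallback, setting out from 1 and coming back at 6: acid 1 is converted with oxalyl chloride and catalytic DMF (CH2Cl2, rt) into 3,5-dibromo-4-methoxybenzoyl chloride F1. Purchased (R)-(−)-terpinen-4-ol F2 is deprotonated with n-BuLi (THF, −78 °C) and the lithium alkoxide is acylated with F1 (−78 °C → rt) to give 6 directly. The stereocentre then comes from the chiral pool, the cyclohexene ring is bought rather than made, and nerol and steps 1–2 are dropped.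

**Step 3.** The coupling may give reverse-prenyl (γ) isomers, stop after one coupling, or lose boronate by protodeboronation. Fallback, setting out from 6 and coming back at 8: 6 is coupled twice with allylboronic acid pinacol ester (Pd(dppf)Cl2, aq K3PO4, THF, 60 °C), where no α/γ question arises, to give (1R)-4-methyl-1-(propan-2-yl)cyclohex-3-en-1-yl 4-methoxy-3,5-di(prop-2-en-1-yl)benzoate F3. Both terminal allyl groups of F3 are then converted into prenyl groups by cross-metathesis with excess 2-methylbut-2-ene (Grubbs II, CH2Cl2, 40 °C), giving 8. The trisubstituted ring alkene does not take part.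

**Step 1 (low risk).** N-acylurea formation or partial Z/E erosion of the allylic alcohol is possible. Fallback, setting out from 2 and coming back at 3: nerol 2 is converted with PBr3 (Et2O, −10 °C) into neryl bromide F4. The caesium carboxylate of 1 (Cs2CO3, DMF, rt) is then O-alkylated with F4 in an SN2 reaction to give 3, so the acid acts as nucleophile instead of acyl donor.

## Further compounds

F1 | step 2 | 3,5-dibromo-4-methoxybenzoyl chloride | COc1c(Br)cc(cc1Br)C(Cl)=O
F2 | step 2 | (R)-(−)-terpinen-4-ol, (1R)-4-methyl-1-(propan-2-yl)cyclohex-3-en-1-ol (purchased reagent of the fallback) | O[C@@]1(C(C)C)CC=C(C)CC1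
F3 | step 3 | (1R)-4-methyl-1-(propan-2-yl)cyclohex-3-en-1-yl 4-methoxy-3,5-di(prop-2-en-1-yl)benzoate | COc1c(CC=C)cc(cc1CC=C)C(=O)O[C@@]1(C(C)C)CC=C(C)CC1
F4 | step 1 | neryl bromide, (2Z)-1-bromo-3,7-dimethylocta-2,6-diene | BrC/C=C(C)\CCC=C(C)C
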